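East climbs faster than south, but it is both warmer and richer in free catalyst, so we have to separate those two effects before we can judge a cold flask and a warmed one.

the same everywhere: starting material 0.010 M (fed, over 1.5 min)
- south: coupling partner 0.020 M; free catalyst 1.6 mM; temperature 6 °C; run made earlier; the fed solution adds 0.25 times the starting volume
- east: coupling partner 0.020 M; free catalyst 2.7 mM; temperature 20 °C; run made earlier; the fed solution adds 0.25 times the starting volume
- spring: coupling partner 0.0200 M; free catalyst 1.3 mM; at 0 °C until 1.5 min, from then on at 25 °C; the fed solution adds 0.25 times the starting volume; time 25 min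
- dusk: coupling partner 0.0200 M; free catalyst 2.0 mM; at 0 °C throughout; the fed solution adds 0.25 times the starting volume; time 25 min

- south (time / min: target / %): 1.50: 3; 5.00: 5; 8.00: 9; 15.0: 25; 20.0: 33; 25.0: 43
- east (time / min: target / %): 0.667: 1; 1.00: 3; 2.00: 7; 4.00: 30; 6.00: 44; 10.0: 67

(each reading ± 1.5 percentage points)

- amounts are per litre of the starting volume; all of the dose is in the solution fed
- percentages count the whole charge, also what has not yet gone in

- which of the two ends with the higher amount of target, in percent of the starting material charged ("neither" if they lie within 2 percentage points) (spring / dusk / neither)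
- target at the end, in percent of the starting material charged, spring
- target at the end, in percent of the starting material charged, dusk

First we take the main step by itself. Late in each run we treat the unreacted fraction of the charge as decaying exponentially, which gives a first-order constant from two readings:

south: fraction left 75 percentage points at 15.0 min, 57 points at 25.0 min, so 0.0274 min⁻¹
east: fraction left 70 points at 4.00 min, 33 points at 10.0 min, so 0.125 min⁻¹

We take the rate as proportional to free catalyst and divide each constant by the catalyst charge, diluted by the feed. South gives 0.0214 mM⁻¹ min⁻¹ and east 0.0580 mM⁻¹ min⁻¹. Extrapolating these readings exponentially in temperature gives the turnover constant, the first-order constant per unit of diluted catalyst, as 0.0140 mM⁻¹ min⁻¹ at 0 °C and 0.0828 mM⁻¹ min⁻¹ at 25 °C.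

Dusk then has 0.0224 min⁻¹ and spring 0.0861 min⁻¹. Running from time zero, these give 42.9% for dusk and 88.4% for spring.

Next we add the lag. Tracing each decay back to a fraction of one gives an apparent start, read as 4.52 min for south and 1.15 min for east. The same extrapolation gives 8.11 min when cold and 0.709 min when warm. We count spring's cold 1.5 min as lost and start its warm lag at the change of temperature:

dusk: 31.5%
spring: 86.0%

Last comes the rest. South, east, spring and dusk share one starting material charge and carry coupling partner at twice that amount. We therefore can't read an order in either, so we leave both inside the constant, and our two numbers carry no allowance for coupling partner running down. So we expect spring to end higher.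

The forecast chose spring, with 84% (72% to 93%) for spring and 31% (23% to 39%) for dusk, holding that the "late parts of both runs look first order in starting material".

Spring ends at 90.2% and dusk at 30.4%, so spring is higher, with spring 4.2 points above our reckoning and dusk 1.1 points below it.

    coupling partner + catalyst intermediate B → catalyst intermediate C (k = 44.0 M⁻¹ min⁻¹, Ea = 41.0 kJ mol⁻¹)
    catalyst intermediate E → free catalyst + target (k = 0.720 min⁻¹, Ea = 82.0 kJ mol⁻¹)
    catalyst intermediate A → catalyst intermediate B (k = 0.700 min⁻¹, Ea = 76.0 kJ mol⁻¹)
    starting material + free catalyst ⇌ catalyst intermediate A (K = 35.0 M⁻¹, k = 5900 M⁻¹ min⁻¹, Ea = 44.0 kJ mol⁻¹, ΔH = −31.0 kJ mol⁻¹)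
    catalyst intermediate D → catalyst intermediate E (k = 0.390 min⁻¹, Ea = 70.0 kJ mol⁻¹)
    catalyst intermediate C → by-product + catalyst intermediate D (k = 18.0 min⁻¹, Ea = 58.0 kJ mol⁻¹)
    (constants at 0 °C)

At the end 91.9% of the catalyst stands free in spring and 53.6% in dusk. Reading dusk at 1.0 h, the turnover constant 0.0140 mM⁻¹ min⁻¹ and the lag give 68.7%, and the computed result is 67.8%.

All runs are calculated for substances that don't exist; the scatter is artificial.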